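## The problem

CNP0206369.0 is a linear chain of eight benzene rings joined by seven diaryl ether oxygens and carrying 21 free phenolic hydroxyls. It has no stereocenter, so the whole task is one of position, not of space. Read from the phloroglucinol end, the rings are:

- ring A: hydroxyls on A1, A3 and A5, bonded through A2–O to B1;
- rings B, D and F: chain oxygens on carbons 1 and 4, hydroxyls on 3 and 5;
- rings C, E and G: chain oxygens on the adjacent carbons 1 and 2, hydroxyls on 3, 4 and 5;
- ring H: a 3,4,5-trihydroxyphenyl cap on the G2 oxygen.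

Only two kinds of inter-ring bond recur, X4–O–Y1 (X = B, D, F; Y = C, E, G) and Y2–O–X1 (X = D, F, H). In each, one oxygen sits between two oxygenated ortho carbons, so every coupling has to use that crowded oxygen as the nucleophile and an open carbon as the electrophile. The hardest single bond is A2–O–B1, because A2 lies between two hydroxyls of an electron-rich ring that cannot be activated for substitution. The pyrogallol-type rings C, E, G and H and the phloroglucinol ring A are oxidised by air in base, so the hydroxyls must stay masked during assembly and be released in one last non-oxidising step. The feature that opens the key step is the 1,3,5-oxygen pattern of ring A around A2. A3, A1 and A5 are the carbonyl carbons C3, C5 and C7 of a 3,5-dioxoheptanedioate, and A2 is its tetrahedral C4. Ring A can therefore be folded from an open chain after the A2–O bond has been made at sp3 carbon.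

## Retrosynthesis

**34 to 33.** The eighteen O–CH3 bonds on rings B to H are cut. Methyl is chosen over benzyl because the ring monomers are available as methyl ethers and survive base, peracid, silylation and enolate chemistry. Ring A needs no protection, since its three hydroxyls are born free in the ring-forming step. The forward reaction must cleave eighteen aryl methyl ethers and no diaryl ether; BBr3 does this.

**33 to 31.** The C–C bond from A4 to a carboxyl carbon is added back, giving methyl 2,4,6-trihydroxybenzoate 31 (acid 32 is the passing intermediate). This ester is the trace of the open chain. Its removal asks only for hydrolysis and the easy decarboxylation of a phloroglucinol carboxylic acid.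

**31 to 30 (key cut).** The A4–A5 bond is cut, which opens ring A to the symmetric dimethyl 4-aryloxy-3,5-dioxoheptanedioate 30. The neighbouring cut, A2–O as a diaryl ether, would require substitution at a carbon flanked by two oxygens on a deactivated ring. Opening the ring instead turns A2 into an sp3 carbon and leaves a chain with no ring and no aryl–aryl ether to make. The forward step needs C-acylation (Claisen) to win over O-acylation; no aldol-type ring is geometrically possible.

**30 to 28 and 29.** The C4–C5 bond of the chain is cut. C4 is the γ-carbon of an acetoacetate, and its 1,3-bis(silyl enol ether) 28 is a neutral carbon nucleophile that tolerates the acidic methylene of methyl malonyl chloride 29. The two-directional cut (an aryloxymalonyl unit plus two acetate anions) was set aside, because a doubly activated aryloxymalonic acid tends toward ketene formation, decarboxylation and pyranone closure. Diene 28 comes from keto ester 26 through mono silyl ether 27.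

**26 to 24 and 25.** The C4–O bond of the chain (the future A2–O bond) is cut to heptamer phenol 24 and methyl 4-chloro-3-oxobutanoate 25. The B1 hydroxyl has two free ortho positions, so this is an ordinary phenoxide alkylation.

**24 to 23, 22 and 20.** The B1 hydroxyl is traced to a bromide (23), chosen because bromine is inert to SNAr and peracid and the ring B monomer 3 is bought with it in place. The H4 methoxy is traced to phenol 22 and that to aldehyde 20.

**20 back to 3, 2 and 7.** Each ether is cut between a phenoxide and a fluoro-benzaldehyde: 20 from 19 and 7; 19 (via 17) from 16 and 2; 16 (via 14) from 13 and 7; 13 (via 11) from 10 and 2; 10 (via 8) from 6 and 7; 6 (via 4) from 3 and 2. The chain is grown from ring B toward ring H because in this direction the crowded oxygen is always the nucleophile. In 7 the fluorine is para to the formyl group and has two free ortho positions; in 2 it is ortho to the formyl group and has one. Growth from ring H would require fluoride displacement at carbons flanked by two substituents and conjugated with two methoxy donors. Each formyl group activates one coupling and then becomes the next nucleophile by Dakin oxidation, so only two monomers are needed for seven rings.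

**2 to 1.** The formyl C–C bond is cut. Fluoroarene 1 has two equivalent free positions, so formylation can give only one product.

## Roads not taken

**Alternative 1:** The cut removes nothing from the skeleton; it traces the four hydroxyls on C4, E4, G4 and H4 to formyl groups in tetra-aldehyde A2. In the forward step a peracid converts the four aldehydes to aryl formates, and methanolysis gives tetraphenol A1.

- Merits: the formyl groups can serve as SNAr activators during assembly and are carried unchanged until the end. No oxidation is needed between couplings, so larger fragments could be joined convergently.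
- Weak points: a formyl group on position 4 of rings C, E and G activates carbon 1 but is meta to carbon 2, so the three Y2–O bonds get no help from it. Rings B, D and F carry no formyl group at all. Four oxidations must succeed on one molecule, and the step itself forms no inter-ring bond.
- Comparison: this road is better in convergence and, if the fragment couplings worked, shorter. Against that, the chosen plan uses the same oxidation one aldehyde at a time, where each formyl both activates a coupling and becomes the next nucleophile. It also makes the A2–O bond at sp3 carbon and leaves ring A unprotected, so eighteen ethers are cleaved at the end instead of twenty-one.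

**Alternative 2:** The cut is the G5–G6 bond and with it the whole of ring G. The α-metalated vinyl ether A6 of a hexamer A–F is added to dimethyl squarate A5 and the adduct is protected, giving cyclobutenone A4. Heating opens the four-membered ring to a dienylketene, which closes by 6π electrocyclisation and enolises to heptamer A3.

- Merits: all five oxygens of ring G are placed without regiochemical doubt. The G5 hydroxyl emerges free and distinct from the protected G2 oxygen. The thermal ring expansion of 4-alkenylcyclobutenones is well established.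
- Weak points: A6 must be metalated with a strong alkyllithium base in the presence of fourteen methoxy groups and five diaryl ethers, where ortho-metalation competes. The hexamer has to be made by other chemistry anyway. Ring H must still be attached to the crowded G2 oxygen afterwards.
- Comparison: as a ring-forming reaction on substituted substrates this one is better precedented than the chosen key step. Against that, the chosen plan builds a terminal ring, so nothing follows it but deprotection. Its precursor is attached by a plain phenoxide alkylation, and no organolithium is used on the oligomer.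

**Alternative 3:** The cut takes out both ether bonds of ring E. In one pot the D4 phenoxide of tetramer A9 displaces the fluoride para to a formyl group of linchpin A8, and the F1 phenoxide of trimer A10 then displaces the second fluoride, giving octamer dialdehyde A7.

- Merits: the assembly is 4 + 1 + 3, the most convergent of all, and the longest linear sequence is roughly halved. The two fluorides differ in activation, so the order of addition is programmed.
- Weak points: the second fluoride is ortho to a formyl group but para to a methoxy group, and it is flanked by the newly attached tetramer. It must be displaced by a trimer-sized phenoxide. Ortho-dialdehydes disproportionate to phthalides under hot carbonate. The two adjacent formyl groups then need a double Dakin oxidation to a catechol, which peracids oxidise further. A9 and A10 still require their own syntheses with the same two ether types.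
- Comparison: if it worked, this road would beat the chosen plan in convergence and in material throughput. Against that, every coupling in the chosen plan is a single SNAr on a mono-aldehyde, no vicinal dialdehyde is carried, and the most hindered ether is not made as a diaryl ether at all.

Key step: step 20

## Route

Assumption: 5-fluoro-1,2,3-trimethoxybenzene (1) is taken as a catalogue fluoroarene; should it have to be made, Balz–Schiemann fluorination of 3,4,5-trimethoxyaniline adds one step.

Assumption: silyl enol ethers 27 and 28 may form as mixtures of double-bond isomers; the isomer drawn is the expected main one, and the geometry is erased in step 19.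

Step 1
Reactants: 1 5-fluoro-1,2,3-trimethoxybenzene
Product: 2 6-fluoro-2,3,4-trimethoxybenzaldehyde
Conditions: Cl2CHOMe, TiCl4, CH2Cl2, 0 °C; then H2O
Reagents that add atoms: dichloromethyl methyl ether, COC(Cl)Cl; water, O
Why: Rieche formylation (electrophilic aromatic substitution by the TiCl4-activated chloro ether, then hydrolysis). The two free positions of 1 are equivalent and each is ortho and para to methoxy groups, so one aldehyde forms, with fluorine ortho to the formyl group.

Step 2
Reactants: 3 4-bromo-2,6-dimethoxyphenol; 2 6-fluoro-2,3,4-trimethoxybenzaldehyde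
Product: 4 dimer B–C aldehyde
Conditions: Cs2CO3, DMSO, 100 °C, argon
Reagents that add atoms: none
Why: SNAr (addition–elimination) of the phenoxide at the fluoride ortho to the formyl group forms B4–O–C1. The crowded oxygen is the nucleophile, the attacked carbon has a free ortho position, and the unactivated aryl bromide does not react.

Step 3
Reactants: 4 dimer B–C aldehyde
Product: 6 dimer B–C phenol, via dimer B–C formate 5 (not isolated)
Conditions: mCPBA, CH2Cl2, 0 °C to rt; aq. Na2S2O3/NaHCO3 wash; then K2CO3 (cat.), MeOH, rt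
Reagents that add atoms: 3-chloroperoxybenzoic acid (mCPBA), OOC(=O)c1cccc(Cl)c1
Why: Dakin-type Baeyer–Villiger oxidation: in the peracid adduct the aryl group, electron-rich through ortho and para oxygens, migrates in preference to hydride and gives formate 5, which methanol cleaves. The phenol is released only after the peracid has been washed out, so it is not oxidised further.

Step 4
Reactants: 6 dimer B–C phenol; 7 4-fluoro-2,6-dimethoxybenzaldehyde
Product: 8 trimer B–D aldehyde
Conditions: Cs2CO3, DMSO, 110 °C, argon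
Reagents that add atoms: none
Why: SNAr para to the formyl group of 7 forms C2–O–D1. Both methoxy groups of 7 are meta to fluorine and do not deactivate it, and the attacked carbon has two free ortho positions, so the di-ortho-substituted phenoxide can reach it.

Step 5
Reactants: 8 trimer B–D aldehyde
Product: 10 trimer B–D phenol, via trimer B–D formate 9 (not isolated)
Conditions: mCPBA, CH2Cl2, 0 °C to rt; aq. Na2S2O3/NaHCO3 wash; then K2CO3 (cat.), MeOH, rt
Reagents that add atoms: 3-chloroperoxybenzoic acid (mCPBA), OOC(=O)c1cccc(Cl)c1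
Why: Dakin-type Baeyer–Villiger oxidation; the 2,6-dimethoxy-4-aryloxyphenyl group migrates readily and methanolysis of formate 9 frees the D4 hydroxyl.

Step 6
Reactants: 10 trimer B–D phenol; 2 6-fluoro-2,3,4-trimethoxybenzaldehyde
Product: 11 tetramer B–E aldehyde
Conditions: Cs2CO3, DMSO, 110 °C, argon
Reagents that add atoms: none
Why: SNAr ortho to the formyl group, as in step 2, forms D4–O–E1. No other ring of the chain carries an activating group, so the existing ethers are not exchanged.

Step 7
Reactants: 11 tetramer B–E aldehyde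
Product: 13 tetramer B–E phenol, via tetramer B–E formate 12 (not isolated)
Conditions: mCPBA, CH2Cl2, 0 °C to rt; aq. Na2S2O3/NaHCO3 wash; then K2CO3 (cat.), MeOH, rt
Reagents that add atoms: 3-chloroperoxybenzoic acid (mCPBA), OOC(=O)c1cccc(Cl)c1
Why: Dakin-type Baeyer–Villiger oxidation as in step 3; aryl migration and methanolysis of formate 12 free the E2 hydroxyl.

Step 8
Reactants: 13 tetramer B–E phenol; 7 4-fluoro-2,6-dimethoxybenzaldehyde
Product: 14 pentamer B–F aldehyde
Conditions: Cs2CO3, DMSO, 110 °C, argon
Reagents that add atoms: none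
Why: SNAr para to the formyl group, as in step 4, forms E2–O–F1.

Step 9
Reactants: 14 pentamer B–F aldehyde
Product: 16 pentamer B–F phenol, via pentamer B–F formate 15 (not isolated)
Conditions: mCPBA, CH2Cl2, 0 °C to rt; aq. Na2S2O3/NaHCO3 wash; then K2CO3 (cat.), MeOH, rt
Reagents that add atoms: 3-chloroperoxybenzoic acid (mCPBA), OOC(=O)c1cccc(Cl)c1
Why: Dakin-type Baeyer–Villiger oxidation as in step 5; frees the F4 hydroxyl.

Step 10
Reactants: 16 pentamer B–F phenol; 2 6-fluoro-2,3,4-trimethoxybenzaldehyde
Product: 17 hexamer B–G aldehyde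
Conditions: Cs2CO3, DMSO, 110 °C, argon
Reagents that add atoms: none
Why: SNAr ortho to the formyl group, as in steps 2 and 6, forms F4–O–G1; the phenoxide oxygen projects beyond the bulk of the pentamer.

Step 11
Reactants: 17 hexamer B–G aldehyde
Product: 19 hexamer B–G phenol, via hexamer B–G formate 18 (not isolated)
Conditions: mCPBA, CH2Cl2, 0 °C to rt; aq. Na2S2O3/NaHCO3 wash; then K2CO3 (cat.), MeOH, rt
Reagents that add atoms: 3-chloroperoxybenzoic acid (mCPBA), OOC(=O)c1cccc(Cl)c1
Why: Dakin-type Baeyer–Villiger oxidation as in step 3; frees the G2 hydroxyl.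

Step 12
Reactants: 19 hexamer B–G phenol; 7 4-fluoro-2,6-dimethoxybenzaldehyde
Product: 20 heptamer B–H aldehyde
Conditions: Cs2CO3, DMSO, 110 °C, argon
Reagents that add atoms: none
Why: SNAr para to the formyl group, as in step 4, forms G2–O–H1 and brings in ring H with its two flanking methoxy groups.

Step 13
Reactants: 20 heptamer B–H aldehyde
Product: 22 heptamer H4 phenol, via heptamer B–H formate 21 (not isolated)
Conditions: mCPBA, CH2Cl2, 0 °C to rt; aq. Na2S2O3/NaHCO3 wash; then K2CO3 (cat.), MeOH, rt
Reagents that add atoms: 3-chloroperoxybenzoic acid (mCPBA), OOC(=O)c1cccc(Cl)c1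
Why: Dakin-type Baeyer–Villiger oxidation as in step 5; frees the H4 hydroxyl, the last oxygen of the heptamer.

Step 14
Reactants: 22 heptamer H4 phenol
Product: 23 heptamer bromide
Conditions: MeI, K2CO3, DMF, 40 °C
Reagents that add atoms: iodomethane, CI
Why: Williamson methylation of the 2,6-dimethoxyphenol; a methyl electrophile is small enough for the flanked oxygen. Ring H thereby gets the same protecting group as all other rings.

Step 15
Reactants: 23 heptamer bromide
Product: 24 heptamer phenol B–H
Conditions: Pd2(dba)3 (cat.), tBuXPhos (cat.), KOH, 1,4-dioxane/H2O, 100 °C; then aq. HCl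
Reagents that add atoms: potassium hydroxide, [K+].[OH-]
Why: Palladium-catalysed hydroxylation of an aryl bromide (C–O cross-coupling with hydroxide under a bulky biarylphosphine). The bromide has two free ortho positions, and methyl and diaryl ethers are inert to hydroxide here.

Step 16
Reactants: 24 heptamer phenol B–H; 25 methyl 4-chloro-3-oxobutanoate
Product: 26 methyl 4-(heptamer-oxy)-3-oxobutanoate
Conditions: K2CO3, KI (cat.), acetone, reflux
Reagents that add atoms: none
Why: Williamson ether synthesis (SN2 at the primary α-chloroketone carbon) by an unhindered phenoxide makes the future A2–O bond at sp3 carbon. The β-keto ester sits as its C2 enolate, which shields the ketone from self-condensation.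

Step 17
Reactants: 26 methyl 4-(heptamer-oxy)-3-oxobutanoate
Product: 27 mono silyl enol ether
Conditions: Me3SiCl, Et3N, toluene, rt
Reagents that add atoms: chlorotrimethylsilane, C[Si](C)(C)Cl
Why: O-silylation of the β-keto ester enol under soft enolisation, the usual first stage toward a 1,3-bis(silyl enol ether).

Step 18
Reactants: 27 mono silyl enol ether
Product: 28 1,3-bis(silyl enol ether)
Conditions: LDA, THF, −78 °C; Me3SiCl, −78 °C to rt; filtration, concentration (used crude)
Reagents that add atoms: chlorotrimethylsilane, C[Si](C)(C)Cl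
Why: Vinylogous (γ) deprotonation of the β-silyloxy enoate and O-silylation of the dienolate, the usual second stage of 1,3-bis(silyl enol ether) synthesis. LDA at −78 °C does not metalate methoxyarenes.

Step 19
Reactants: 28 1,3-bis(silyl enol ether); 29 methyl 3-chloro-3-oxopropanoate
Product: 30 dimethyl 4-(heptamer-oxy)-3,5-dioxoheptanedioate
Conditions: CH2Cl2, −78 °C to rt; aq. NaHCO3 work-up
Reagents that add atoms: none
Why: Mukaiyama-type C-acylation of a 1,3-bis(silyl enol ether) at its terminal carbon by an acid chloride without Lewis acid, the known route from such dienes and methyl malonyl chloride to 3,5-dioxopimelates; it forms C4–C5. The neutral silyl nucleophile tolerates the acidic methylene of 29, and the bicarbonate work-up avoids acid-induced cyclodehydration onto ring B.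

Step 20
Reactants: 30 dimethyl 4-(heptamer-oxy)-3,5-dioxoheptanedioate
Product: 31 methyl 3-(heptamer-oxy)-2,4,6-trihydroxybenzoate
Conditions: Mg(OMe)2, MeOH, reflux, argon; then aq. HCl, 0 °C
Reagents that add atoms: none
Why: Dieckmann-type intramolecular Claisen condensation, the known cyclisation of 3,5-dioxopimelates and related poly-β-carbonyl esters to phloroglucinol carboxylates, here with an aryloxy group on C4. Mg(OMe)2 first removes the most acidic proton (C4–H, between two ketones and next to oxygen), and the magnesium chelate of the central diketone is no longer electrophilic, which suppresses retro-Claisen scission by methoxide. A second deprotonation at C2 gives the ester enolate, which adds to the C7 ester carbonyl in a 6-exo-trig closure; loss of methoxide forms the A4–A5 bond and ring A as a cyclohexanetrione that enolises at once to the aromatic triol. No stereocenter is created, and C4 becomes the sp2 carbon A2. The chain is symmetric about C4, so closure from either end gives the same ester. The selectivity needed is C- over O-acylation: attack of the C3 enolate oxygen on the C7 ester would give a 4-hydroxy-2-pyranone, but that lactone reopens in methanolic methoxide, whereas the aromatic phenoxide of 31 forms irreversibly and drains the equilibrium. Every other carbon nucleophile–electrophile pairing in 30 would give a four-membered ring, so no aldol-type isomer can arise.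

Step 21
Reactants: 31 methyl 3-(heptamer-oxy)-2,4,6-trihydroxybenzoate
Product: 33 ring A triol, via benzoic acid 32 (not isolated)
Conditions: KOH, H2O/MeOH, 80 °C, argon; then aq. HCl, 60 °C
Reagents that add atoms: none
Why: Saponification followed by decarboxylation of 2,4,6-trihydroxybenzoic acid 32, which loses CO2 on gentle warming in acid because ipso protonation gives a β-keto acid tautomer. Argon protects the phloroglucinol ring while it is a phenoxide.

Step 22
Reactants: 33 ring A triol
Product: 34 CNP0206369.0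
Conditions: BBr3 (excess), CH2Cl2, −78 °C to rt; then MeOH, H2O, argon
Reagents that add atoms: none
Why: Lewis acid-mediated cleavage of aryl methyl ethers: bromide attacks the methyl group of each boron-bound ether. Diaryl ethers offer no sp3 carbon to bromide and survive, and the conditions are non-oxidising.

## Compound list

1 | 5-fluoro-1,2,3-trimethoxybenzene | COc1cc(F)cc(OC)c1OC | starting material
2 | 6-fluoro-2,3,4-trimethoxybenzaldehyde (unit for rings C, E, G) | COc1cc(F)c(C=O)c(OC)c1OC | intermediate
3 | 4-bromo-2,6-dimethoxyphenol (ring B) | COc1cc(Br)cc(OC)c1O | starting material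
4 | dimer B–C aldehyde: 6-(4-bromo-2,6-dimethoxyphenoxy)-2,3,4-trimethoxybenzaldehyde | Brc1cc(OC)c(Oc2cc(OC)c(OC)c(OC)c2C=O)c(OC)c1 | intermediate
5 | dimer B–C formate: 6-(4-bromo-2,6-dimethoxyphenoxy)-2,3,4-trimethoxyphenyl formate | Brc1cc(OC)c(Oc2cc(OC)c(OC)c(OC)c2OC=O)c(OC)c1 | intermediate (not isolated)
6 | dimer B–C phenol: 6-(4-bromo-2,6-dimethoxyphenoxy)-2,3,4-trimethoxyphenol (free C2–OH) | Brc1cc(OC)c(Oc2cc(OC)c(OC)c(OC)c2O)c(OC)c1 | intermediate
7 | 4-fluoro-2,6-dimethoxybenzaldehyde (unit for rings D, F, H) | COc1cc(F)cc(OC)c1C=O | starting material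
8 | trimer B–D aldehyde: 4-[6-(4-bromo-2,6-dimethoxyphenoxy)-2,3,4-trimethoxyphenoxy]-2,6-dimethoxybenzaldehyde (formyl on D4) | Brc1cc(OC)c(Oc2cc(OC)c(OC)c(OC)c2Oc2cc(OC)c(C=O)c(OC)c2)c(OC)c1 | intermediate
9 | trimer B–D formate: formate ester of 10 on the D4 oxygen | Brc1cc(OC)c(Oc2cc(OC)c(OC)c(OC)c2Oc2cc(OC)c(OC=O)c(OC)c2)c(OC)c1 | intermediate (not isolated)
10 | trimer B–D phenol: 4-[6-(4-bromo-2,6-dimethoxyphenoxy)-2,3,4-trimethoxyphenoxy]-2,6-dimethoxyphenol (free D4–OH) | Brc1cc(OC)c(Oc2cc(OC)c(OC)c(OC)c2Oc2cc(OC)c(O)c(OC)c2)c(OC)c1 | intermediate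
11 | tetramer B–E aldehyde: 10 with its D4 oxygen bonded to C6 of a 2,3,4-trimethoxybenzaldehyde ring (ring E; formyl on E2) | Brc1cc(OC)c(Oc2cc(OC)c(OC)c(OC)c2Oc2cc(OC)c(Oc3cc(OC)c(OC)c(OC)c3C=O)c(OC)c2)c(OC)c1 | intermediate
12 | tetramer B–E formate: formate ester of 13 on the E2 oxygen | Brc1cc(OC)c(Oc2cc(OC)c(OC)c(OC)c2Oc2cc(OC)c(Oc3cc(OC)c(OC)c(OC)c3OC=O)c(OC)c2)c(OC)c1 | intermediate (not isolated)
13 | tetramer B–E phenol: 11 with OH in place of the E2 formyl group | Brc1cc(OC)c(Oc2cc(OC)c(OC)c(OC)c2Oc2cc(OC)c(Oc3cc(OC)c(OC)c(OC)c3O)c(OC)c2)c(OC)c1 | intermediate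
14 | pentamer B–F aldehyde: 13 with its E2 oxygen bonded to C4 of a 2,6-dimethoxybenzaldehyde ring (ring F; formyl on F4) | Brc1cc(OC)c(Oc2cc(OC)c(OC)c(OC)c2Oc2cc(OC)c(Oc3cc(OC)c(OC)c(OC)c3Oc3cc(OC)c(C=O)c(OC)c3)c(OC)c2)c(OC)c1 | intermediate
15 | pentamer B–F formate: formate ester of 16 on the F4 oxygen | Brc1cc(OC)c(Oc2cc(OC)c(OC)c(OC)c2Oc2cc(OC)c(Oc3cc(OC)c(OC)c(OC)c3Oc3cc(OC)c(OC=O)c(OC)c3)c(OC)c2)c(OC)c1 | intermediate (not isolated)
16 | pentamer B–F phenol: 14 with OH in place of the F4 formyl group | Brc1cc(OC)c(Oc2cc(OC)c(OC)c(OC)c2Oc2cc(OC)c(Oc3cc(OC)c(OC)c(OC)c3Oc3cc(OC)c(O)c(OC)c3)c(OC)c2)c(OC)c1 | intermediate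
17 | hexamer B–G aldehyde: 16 with its F4 oxygen bonded to C6 of a 2,3,4-trimethoxybenzaldehyde ring (ring G; formyl on G2) | Brc1cc(OC)c(Oc2cc(OC)c(OC)c(OC)c2Oc2cc(OC)c(Oc3cc(OC)c(OC)c(OC)c3Oc3cc(OC)c(Oc4cc(OC)c(OC)c(OC)c4C=O)c(OC)c3)c(OC)c2)c(OC)c1 | intermediate
18 | hexamer B–G formate: formate ester of 19 on the G2 oxygen | Brc1cc(OC)c(Oc2cc(OC)c(OC)c(OC)c2Oc2cc(OC)c(Oc3cc(OC)c(OC)c(OC)c3Oc3cc(OC)c(Oc4cc(OC)c(OC)c(OC)c4OC=O)c(OC)c3)c(OC)c2)c(OC)c1 | intermediate (not isolated)
19 | hexamer B–G phenol: 17 with OH in place of the G2 formyl group | Brc1cc(OC)c(Oc2cc(OC)c(OC)c(OC)c2Oc2cc(OC)c(Oc3cc(OC)c(OC)c(OC)c3Oc3cc(OC)c(Oc4cc(OC)c(OC)c(OC)c4O)c(OC)c3)c(OC)c2)c(OC)c1 | intermediate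
20 | heptamer B–H aldehyde: 19 with its G2 oxygen bonded to C4 of a 2,6-dimethoxybenzaldehyde ring (ring H; formyl on H4) | Brc1cc(OC)c(Oc2cc(OC)c(OC)c(OC)c2Oc2cc(OC)c(Oc3cc(OC)c(OC)c(OC)c3Oc3cc(OC)c(Oc4cc(OC)c(OC)c(OC)c4Oc4cc(OC)c(C=O)c(OC)c4)c(OC)c3)c(OC)c2)c(OC)c1 | intermediate
21 | heptamer B–H formate: formate ester of 22 on the H4 oxygen | Brc1cc(OC)c(Oc2cc(OC)c(OC)c(OC)c2Oc2cc(OC)c(Oc3cc(OC)c(OC)c(OC)c3Oc3cc(OC)c(Oc4cc(OC)c(OC)c(OC)c4Oc4cc(OC)c(OC=O)c(OC)c4)c(OC)c3)c(OC)c2)c(OC)c1 | intermediate (not isolated)
22 | heptamer H4 phenol: 20 with OH in place of the H4 formyl group | Brc1cc(OC)c(Oc2cc(OC)c(OC)c(OC)c2Oc2cc(OC)c(Oc3cc(OC)c(OC)c(OC)c3Oc3cc(OC)c(Oc4cc(OC)c(OC)c(OC)c4Oc4cc(OC)c(O)c(OC)c4)c(OC)c3)c(OC)c2)c(OC)c1 | intermediate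
23 | heptamer bromide: 22 with OMe on H4 (Br on B1; eighteen methyl ethers) | Brc1cc(OC)c(Oc2cc(OC)c(OC)c(OC)c2Oc2cc(OC)c(Oc3cc(OC)c(OC)c(OC)c3Oc3cc(OC)c(Oc4cc(OC)c(OC)c(OC)c4Oc4cc(OC)c(OC)c(OC)c4)c(OC)c3)c(OC)c2)c(OC)c1 | intermediate
24 | heptamer phenol B–H: 23 with OH in place of Br on B1 | Oc1cc(OC)c(Oc2cc(OC)c(OC)c(OC)c2Oc2cc(OC)c(Oc3cc(OC)c(OC)c(OC)c3Oc3cc(OC)c(Oc4cc(OC)c(OC)c(OC)c4Oc4cc(OC)c(OC)c(OC)c4)c(OC)c3)c(OC)c2)c(OC)c1 | intermediate
25 | methyl 4-chloro-3-oxobutanoate | COC(=O)CC(=O)CCl | starting material
26 | methyl 4-(heptamer B–H 1-oxy)-3-oxobutanoate | COC(=O)CC(=O)COc1cc(OC)c(Oc2cc(OC)c(OC)c(OC)c2Oc2cc(OC)c(Oc3cc(OC)c(OC)c(OC)c3Oc3cc(OC)c(Oc4cc(OC)c(OC)c(OC)c4Oc4cc(OC)c(OC)c(OC)c4)c(OC)c3)c(OC)c2)c(OC)c1 | intermediate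
27 | mono silyl enol ether: methyl (Z)-4-(heptamer B–H 1-oxy)-3-(trimethylsilyloxy)but-2-enoate | COC(=O)/C=C(\O[Si](C)(C)C)COc1cc(OC)c(Oc2cc(OC)c(OC)c(OC)c2Oc2cc(OC)c(Oc3cc(OC)c(OC)c(OC)c3Oc3cc(OC)c(Oc4cc(OC)c(OC)c(OC)c4Oc4cc(OC)c(OC)c(OC)c4)c(OC)c3)c(OC)c2)c(OC)c1 | intermediate
28 | 1,3-bis(silyl enol ether): (1Z,3Z)-4-(heptamer B–H 1-oxy)-1-methoxy-1,3-bis(trimethylsilyloxy)buta-1,3-diene | CO/C(O[Si](C)(C)C)=C/C(O[Si](C)(C)C)=C/Oc1cc(OC)c(Oc2cc(OC)c(OC)c(OC)c2Oc2cc(OC)c(Oc3cc(OC)c(OC)c(OC)c3Oc3cc(OC)c(Oc4cc(OC)c(OC)c(OC)c4Oc4cc(OC)c(OC)c(OC)c4)c(OC)c3)c(OC)c2)c(OC)c1 | intermediate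
29 | methyl 3-chloro-3-oxopropanoate (methyl malonyl chloride) | COC(=O)CC(Cl)=O | starting material
30 | dimethyl 4-(heptamer B–H 1-oxy)-3,5-dioxoheptanedioate | COC(=O)CC(=O)C(Oc1cc(OC)c(Oc2cc(OC)c(OC)c(OC)c2Oc2cc(OC)c(Oc3cc(OC)c(OC)c(OC)c3Oc3cc(OC)c(Oc4cc(OC)c(OC)c(OC)c4Oc4cc(OC)c(OC)c(OC)c4)c(OC)c3)c(OC)c2)c(OC)c1)C(=O)CC(=O)OC | intermediate
31 | methyl 3-(heptamer B–H 1-oxy)-2,4,6-trihydroxybenzoate (octamer; ring A as ester) | COC(=O)c1c(O)cc(O)c(Oc2cc(OC)c(Oc3cc(OC)c(OC)c(OC)c3Oc3cc(OC)c(Oc4cc(OC)c(OC)c(OC)c4Oc4cc(OC)c(Oc5cc(OC)c(OC)c(OC)c5Oc5cc(OC)c(OC)c(OC)c5)c(OC)c4)c(OC)c3)c(OC)c2)c1O | intermediate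
32 | 3-(heptamer B–H 1-oxy)-2,4,6-trihydroxybenzoic acid | OC(=O)c1c(O)cc(O)c(Oc2cc(OC)c(Oc3cc(OC)c(OC)c(OC)c3Oc3cc(OC)c(Oc4cc(OC)c(OC)c(OC)c4Oc4cc(OC)c(Oc5cc(OC)c(OC)c(OC)c5Oc5cc(OC)c(OC)c(OC)c5)c(OC)c4)c(OC)c3)c(OC)c2)c1O | intermediate (not isolated)
33 | ring A triol: 2-(heptamer B–H 1-oxy)benzene-1,3,5-triol (rings B–H as eighteen methyl ethers) | Oc1cc(O)c(Oc2cc(OC)c(Oc3cc(OC)c(OC)c(OC)c3Oc3cc(OC)c(Oc4cc(OC)c(OC)c(OC)c4Oc4cc(OC)c(Oc5cc(OC)c(OC)c(OC)c5Oc5cc(OC)c(OC)c(OC)c5)c(OC)c4)c(OC)c3)c(OC)c2)c(O)c1 | intermediate
34 | CNP0206369.0 (octamer with 21 free hydroxyls) | Oc1cc(O)c(Oc2cc(O)c(Oc3cc(O)c(O)c(O)c3Oc3cc(O)c(Oc4cc(O)c(O)c(O)c4Oc4cc(O)c(Oc5cc(O)c(O)c(O)c5Oc5cc(O)c(O)c(O)c5)c(O)c4)c(O)c3)c(O)c2)c(O)c1 | target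

## Step count and least certain steps

Total: 22 steps. Longest linear sequence: 22 steps (from 1; 21 steps counted from 3).

**Step 20 (key step).** The likeliest failure is retro-Claisen scission of the C3–C4 bond by methoxide, before the second enolate can close the ring; this would return 26 and dimethyl malonate. The second risk is that the material stalls as the O-acylated pyranone if ring reopening is slow under magnesium chelation. Fallback: set out from 24 and abandon the ring construction. A copper-catalysed Ullmann coupling of 24 with 2-iodo-1,3,5-trimethoxybenzene (CuI, picolinic acid, K3PO4, DMSO, 90 °C) gives the permethylated octamer F1. The unhindered B1 phenoxide is the nucleophile, and this catalyst system accepts di-ortho-substituted aryl iodides. BBr3 then cleaves all twenty-one methyl ethers of F1, and the route is rejoined at 34.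

**Step 19.** Acylation may go to oxygen or to C2 instead of the aryloxy-bearing terminal carbon, which is more crowded than in the parent diene. The acid chloride may be lost as a ketene, or the product may cyclodehydrate onto the electron-rich B2 position if the work-up turns acidic. Fallback: set out from 25 and move the C–C bond formation to small molecules. Silylation of 25 (Me3SiCl, Et3N) gives methyl (Z)-4-chloro-3-(trimethylsilyloxy)but-2-enoate F2. LDA and Me3SiCl give 4-chloro-1-methoxy-1,3-bis(trimethylsilyloxy)buta-1,3-diene F3. Acylation with 29 gives dimethyl 4-chloro-3,5-dioxoheptanedioate F4. The phenoxide of 24 is then alkylated with F4 (K2CO3, acetone, rt), as phenols are with 2-chloro-1,3-diketones, and the route is rejoined at 30.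

**Step 10 (and, less acutely, steps 2 and 6).** The fluorine-bearing carbon of 2 is para to a methoxy donor and the nucleophile is a 2,6-dimethoxyphenoxide on a five-ring chain, so addition may be slow. At the temperature then needed, the aldehyde may disproportionate or methyl ethers may be cleaved by the phenoxide. Fallback: set out from 16 and change the bond-forming mechanism. Rieche formylation of purchased 5-iodo-1,2,3-trimethoxybenzene gives 6-iodo-2,3,4-trimethoxybenzaldehyde F5. Ullmann coupling of 16 with F5 (CuI, picolinic acid, K3PO4, DMSO, 80 °C) uses the ortho-formyl iodide, which reacts far faster than the ring B bromide. The route is rejoined at 17.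

**Step 15.** The aryl–palladium intermediate may be reduced (loss of bromine without oxygenation), or the product phenoxide may compete with hydroxide and give a symmetrical diaryl ether. Fallback: set out from 23 and go through boron. Miyaura borylation (B2pin2, Pd(dppf)Cl2, KOAc, 1,4-dioxane, 90 °C) gives the heptamer pinacol boronate F6. Oxidation with H2O2 and NaOH at 0 °C rejoins the route at 24.

**Step 22.** Cleavage may stop short at some of the eighteen ethers and give partly methylated mixtures that cannot be separated as free polyphenols. The pyrogallol rings may also be oxidised during aqueous work-up. Fallback: set out from 33, run the BBr3 cleavage, and acetylate the crude product directly (Ac2O, pyridine) to the henicosaacetate F7. F7 is stable and can be purified by chromatography on silica. The acetates are then removed by acid methanolysis (HCl in MeOH, rt, argon), which never forms a phenoxide, and the route is rejoined at 34.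

## Further compounds

F1 | step 20 | permethylated octamer: 24 etherified on B1–O with a 2,4,6-trimethoxyphenyl group (21 methyl ethers) | COc1cc(OC)c(Oc2cc(OC)c(Oc3cc(OC)c(OC)c(OC)c3Oc3cc(OC)c(Oc4cc(OC)c(OC)c(OC)c4Oc4cc(OC)c(Oc5cc(OC)c(OC)c(OC)c5Oc5cc(OC)c(OC)c(OC)c5)c(OC)c4)c(OC)c3)c(OC)c2)c(OC)c1
F2 | step 19 | methyl (Z)-4-chloro-3-(trimethylsilyloxy)but-2-enoate | COC(=O)/C=C(\O[Si](C)(C)C)CCl
F3 | step 19 | (1Z,3Z)-4-chloro-1-methoxy-1,3-bis(trimethylsilyloxy)buta-1,3-diene | CO/C(O[Si](C)(C)C)=C/C(O[Si](C)(C)C)=C/Cl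
F4 | step 19 | dimethyl 4-chloro-3,5-dioxoheptanedioate | COC(=O)CC(=O)C(Cl)C(=O)CC(=O)OC
F5 | step 10 | 6-iodo-2,3,4-trimethoxybenzaldehyde | COc1cc(I)c(C=O)c(OC)c1OC
F6 | step 15 | heptamer pinacol boronate: 23 with a 4,4,5,5-tetramethyl-1,3,2-dioxaborolan-2-yl group in place of Br | CC5(C)OB(OC5(C)C)c1cc(OC)c(Oc2cc(OC)c(OC)c(OC)c2Oc2cc(OC)c(Oc3cc(OC)c(OC)c(OC)c3Oc3cc(OC)c(Oc4cc(OC)c(OC)c(OC)c4Oc4cc(OC)c(OC)c(OC)c4)c(OC)c3)c(OC)c2)c(OC)c1
F7 | step 22 | henicosaacetate of 34 (all 21 hydroxyls as acetates) | CC(=O)Oc1cc(OC(C)=O)c(Oc2cc(OC(C)=O)c(Oc3cc(OC(C)=O)c(OC(C)=O)c(OC(C)=O)c3Oc3cc(OC(C)=O)c(Oc4cc(OC(C)=O)c(OC(C)=O)c(OC(C)=O)c4Oc4cc(OC(C)=O)c(Oc5cc(OC(C)=O)c(OC(C)=O)c(OC(C)=O)c5Oc5cc(OC(C)=O)c(OC(C)=O)c(OC(C)=O)c5)c(OC(C)=O)c4)c(OC(C)=O)c3)c(OC(C)=O)c2)c(OC(C)=O)c1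
A1 | alternative 1 | octamer tetraphenol (free hydroxyl on C4, E4, G4, H4; seventeen methyl ethers) | COc1cc(OC)c(Oc2cc(OC)c(Oc3cc(OC)c(O)c(OC)c3Oc3cc(OC)c(Oc4cc(OC)c(O)c(OC)c4Oc4cc(OC)c(Oc5cc(OC)c(O)c(OC)c5Oc5cc(OC)c(O)c(OC)c5)c(OC)c4)c(OC)c3)c(OC)c2)c(OC)c1
A2 | alternative 1 | octamer tetra-aldehyde (formyl on C4, E4, G4, H4; seventeen methyl ethers) | COc1cc(OC)c(Oc2cc(OC)c(Oc3cc(OC)c(C=O)c(OC)c3Oc3cc(OC)c(Oc4cc(OC)c(C=O)c(OC)c4Oc4cc(OC)c(Oc5cc(OC)c(C=O)c(OC)c5Oc5cc(OC)c(C=O)c(OC)c5)c(OC)c4)c(OC)c3)c(OC)c2)c(OC)c1
A3 | alternative 2 | heptamer A–G with ring G as 5-hydroxy-3,4-dimethoxy-2-(methoxymethoxy)phenyl ether | COc1cc(OC)c(Oc2cc(OC)c(Oc3cc(OC)c(OC)c(OC)c3Oc3cc(OC)c(Oc4cc(OC)c(OC)c(OC)c4Oc4cc(OC)c(Oc5cc(O)c(OC)c(OC)c5OCOC)c(OC)c4)c(OC)c3)c(OC)c2)c(OC)c1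
A4 | alternative 2 | 4-[1-(hexamer A–F 4-oxy)vinyl]-2,3-dimethoxy-4-(methoxymethoxy)cyclobut-2-en-1-one | COc1cc(OC)c(Oc2cc(OC)c(Oc3cc(OC)c(OC)c(OC)c3Oc3cc(OC)c(Oc4cc(OC)c(OC)c(OC)c4Oc4cc(OC)c(OC(=C)C5(OCOC)C(OC)=C(OC)C5=O)c(OC)c4)c(OC)c3)c(OC)c2)c(OC)c1
A5 | alternative 2 | dimethyl squarate (3,4-dimethoxycyclobut-3-ene-1,2-dione) | COC1=C(OC)C(=O)C1=O
A6 | alternative 2 | hexamer A–F vinyl ether (vinyloxy on F4) | COc1cc(OC)c(Oc2cc(OC)c(Oc3cc(OC)c(OC)c(OC)c3Oc3cc(OC)c(Oc4cc(OC)c(OC)c(OC)c4Oc4cc(OC)c(OC=C)c(OC)c4)c(OC)c3)c(OC)c2)c(OC)c1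
A7 | alternative 3 | octamer with ring E as 3,4-diformyl-5-methoxy, all other hydroxyls as methyl ethers | COc1cc(OC)c(Oc2cc(OC)c(Oc3cc(OC)c(OC)c(OC)c3Oc3cc(OC)c(Oc4cc(OC)c(C=O)c(C=O)c4Oc4cc(OC)c(Oc5cc(OC)c(OC)c(OC)c5Oc5cc(OC)c(OC)c(OC)c5)c(OC)c4)c(OC)c3)c(OC)c2)c(OC)c1
A8 | alternative 3 | 3,4-difluoro-6-methoxyphthalaldehyde | COc1cc(F)c(F)c(C=O)c1C=O
A9 | alternative 3 | tetramer A–D phenol (free D4–OH) | COc1cc(OC)c(Oc2cc(OC)c(Oc3cc(OC)c(OC)c(OC)c3Oc3cc(OC)c(O)c(OC)c3)c(OC)c2)c(OC)c1
A10 | alternative 3 | trimer F–H phenol (free F1–OH) | Oc1cc(OC)c(Oc2cc(OC)c(OC)c(OC)c2Oc2cc(OC)c(OC)c(OC)c2)c(OC)c1
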